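- I began with the easy count: the recipes give 2.50 equivalents of partner per substrate, and protic impurity, taken one for one, is worth 8.00 % of the partner.

| setting | summer | dawn | larch | cedar | alder | oak |
|---|---|---|---|---|---|---|
| substrate | 0.10 M | 0.10 M | 0.10 M | 0.10 M (fed, over 4.0 h) | 0.10 M | 0.10 M (in portions, 5, over 4.0 h) |
| partner | 0.25 M | 0.38 M | 0.250 M (fed, over 4.0 h) | 0.250 M | 0.250 M | 0.250 M |
| protic impurity | 0.020 M | 0.020 M | 0.0200 M | 0.0200 M | 0.0200 M | 0.0200 M |
| remark | run made earlier | run made earlier | all else is in the flask from the start; the feed brings no volume worth counting | all else is in the flask from the start; the feed brings no volume worth counting | everything together at the start | first portion at the start, last at 4.0 h |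
| time |  |  | 6.0 h | 6.0 h | 6.0 h | 6.0 h |

summer run (percent of the substrate charged)

| time / h | target / % | substrate / % |
|---|---|---|
| 0.250 | 0.7 | 80.4 |
| 0.500 | 5.1 | 63.3 |
| 1.00 | 9.7 | 45.7 |
| 2.00 | 12.5 | 30.0 |
| 4.00 | 10.2 | 23.0 |

dawn run (percent of the substrate charged)

| time / min | target / % | substrate / % |
|---|---|---|
| 8.00 | 0.7 | 90.6 |
| 15.0 | 0 | 80.2 |
| 20.0 | 3.4 | 74.7 |
| 30.0 | 5.6 | 64.8 |
| 40.0 | 8.0 | 56.9 |

(scatter of a reading: 1 percentage point)



- the best flask by amount of target, in percent of the substrate charged; "all alike" if 1.5 percentage points covers them all (larch / cedar / alder / oak / all alike)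
- amount of target at the end, in percent of the substrate charged, larch
- amount of target at the end, in percent of the substrate charged, cedar
- amount of target at the end, in percent of the substrate charged, alder
- amount of target at the end, in percent of the substrate charged, oak

- The bench rule then calls substrate the limiting reagent by charge, so the order of addition shouldn't matter and target should follow the substrate lost.
- The summer run marked the border of that rule: at 2.00 h, the readings gave 0.179 target per substrate lost, far below one.
- The dawn run charged 1.52 times the c(partner) of summer, yet the first-order constants I read were 0.915 /h for summer and 0.868 /h for dawn, so I took substrate loss as indifferent to c(partner).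
- Summer target gained 4.6 percentage points in the half-hour before 1.00 h, then 2.8 points in the next hour, so I took 1.00 h as the working span of a partner charge.
- I carried one quantity, the dosing number, the feed time multiplied by the substrate loss constant: 3.66 for larch.
- I solved both ends and joined them, taking first-order loss: over a window of x loss times, the mean share of substrate already gone is x divided by two for a short window and one minus one over x for a long one, and one minus (one minus exp(−x))/x joins them.
- That first-order loss was my simplification: summer still read 23.0 % substrate at 4.00 h, where it gives 2.57 %.
- On my working span, alder's partner gets x = 0.915, a mean share of 34.5 %; larch's feed gives 73.4 %, which is larger.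
- I took the mean of the last two summer target readings, 11.3 %, for alder, and scaling it by the two shares I reckoned 24.2 % for larch.
- Cedar had received a quarter of its substrate by 1.00 h, so I put cedar below alder; oak starts with a first portion of 0.0200 M substrate, so I put oak below alder too.
- The forecast gave 9.5 % for larch, 5.5 % for cedar, 8.5 % for alder and 6 % for oak, with larch first, and called larch over alder “a slim call”.
- The flasks gave 20.9 % for larch, 1.62 % for cedar, 11.5 % for alder and 2.84 % for oak, so larch was best.

    partner + protic impurity → quenched reagent (k = 0.00780 /M/s)
    second intermediate → side product (k = 6.90 × 10⁻⁴ /s)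
    open intermediate + second intermediate → target (k = 0.00180 /M/s)
    partner → second intermediate (k = 8.30 × 10⁻⁴ /s)
    partner → decomposed reagent (k = 4.10 × 10⁻⁴ /s)
    substrate ⇌ open intermediate (K = 3.10, k = 2.60 × 10⁻⁴ /s)

- When its feed ended at 4.00 h, larch held 17.8 % target, with partner at 5.42 % of its charge.
- At dosing number 3.66 larch ended at 20.9 %, against my 24.2 %; the same larch recipe dosed over 1.20 h, dosing number 1.10, ended at 17.2 %.

The readings are simulated from invented constants; noise was put on by code.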